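**Retrosynthetic overview**
1. C4–aryl bond last: Suzuki–Miyaura coupling of a coumarin 4-triflate with unprotected 3-hydroxy-4-methoxyphenylboronic acid.
2. The triflate comes from 4-hydroxy-5,7,8-trimethoxycoumarin; its pyranone ring is closed by Claisen C-acylation/lactonisation of 2'-hydroxy-3',4',6'-trimethoxyacetophenone with diethyl carbonate.
3. The acetophenone comes from 1,2,3,5-tetramethoxybenzene by Friedel–Crafts acetylation with in-flask chelation-controlled ortho-demethylation.
4. Ring order: the oxygenated benzene ring is bought, the pyranone ring is formed in step 2, the pendant aryl ring is attached in step 4.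

Assumption: the target is achiral (no stereocentre, no stereo-axis that can be resolved), so "single enantiomer" is read as the compound as drawn; nothing stereochemical has to be set.

**Step 1**
Reactants: 1 1,2,3,5-tetramethoxybenzene; 2 acetyl chloride
Product: 4 2'-hydroxy-3',4',6'-trimethoxyacetophenone, via 2',3',4',6'-tetramethoxyacetophenone 3 (not isolated)
Conditions: AcCl (1.3 equiv), AlCl3 (2.5 equiv), Et2O, 0 °C → rt, 24–48 h; then ice/2 M HCl
Reagents that add atoms: acetyl chloride 2, CC(Cl)=O
Why: Friedel–Crafts acylation at one of the two equivalent free positions, after which AlCl3 chelated to the C=O cleaves the more crowded ortho-OMe (the one buttressed by a neighbouring OMe) to give the hydrogen-bonded 2'-phenol; this selectivity is recalled from classical precedent and should be confirmed by HMBC/NOE on 4.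

**Step 2**
Reactants: 4 2'-hydroxy-3',4',6'-trimethoxyacetophenone; 5 diethyl carbonate
Product: 7 4-hydroxy-5,7,8-trimethoxycoumarin, via ethyl 3-(2-hydroxy-3,4,6-trimethoxyphenyl)-3-oxopropanoate 6 (not isolated)
Conditions: NaH (4 equiv), (EtO)2CO (3 equiv), toluene, 110 °C; then H2O, aq HCl to pH 1–2
Reagents that add atoms: diethyl carbonate 5, CCOC(=O)OCC
Why: Claisen condensation of the methyl-ketone enolate with the carbonate followed by lactonisation through the phenoxide, driven by formation of the stabilised 4-hydroxycoumarin anion; no stereocentre is formed.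

**Step 3**
Reactants: 7 4-hydroxy-5,7,8-trimethoxycoumarin; 8 trifluoromethanesulfonic anhydride
Product: 9 5,7,8-trimethoxy-2-oxo-2H-chromen-4-yl trifluoromethanesulfonate
Conditions: Tf2O (1.2 equiv), Et3N (1.5 equiv), CH2Cl2, −10 → 0 °C; cold NaHCO3 wash, short silica plug, use promptly
Reagents that add atoms: trifluoromethanesulfonic anhydride 8, O=S(=O)(OS(=O)(=O)C(F)(F)F)C(F)(F)F
Why: O-sulfonylation of the acidic vinylogous-acid enol gives the vinylogous acyl triflate needed for cross-coupling; no stereocentre is formed.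

**Step 4**
Reactants: 9 5,7,8-trimethoxy-2-oxo-2H-chromen-4-yl trifluoromethanesulfonate; 10 3-hydroxy-4-methoxyphenylboronic acid
Product: 11 3'-hydroxy-5,7,8,4'-tetramethoxy-4-phenylcoumarin
Conditions: 10 (1.3 equiv), Pd(PPh3)4 (5 mol %), 2 M aq Na2CO3 (3 equiv), degassed toluene/EtOH, 85 °C; then aq NH4Cl
Reagents that add atoms: 3-hydroxy-4-methoxyphenylboronic acid 10, COc1ccc(B(O)O)cc1O
Why: Suzuki–Miyaura coupling, in which oxidative addition into the electron-poor enol triflate is fast and the free phenol (as phenoxide) is tolerated, so no protecting group is needed; no stereocentre is formed.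

**Compound list**
1 | 1,2,3,5-tetramethoxybenzene | COc1cc(OC)c(OC)c(OC)c1 | starting material
2 | acetyl chloride | CC(Cl)=O | starting material
3 | 2',3',4',6'-tetramethoxyacetophenone | CC(=O)c1c(OC)cc(OC)c(OC)c1OC | intermediate
4 | 2'-hydroxy-3',4',6'-trimethoxyacetophenone | CC(=O)c1c(OC)cc(OC)c(OC)c1O | intermediate
5 | diethyl carbonate | CCOC(=O)OCC | starting material
6 | ethyl 3-(2-hydroxy-3,4,6-trimethoxyphenyl)-3-oxopropanoate | CCOC(=O)CC(=O)c1c(OC)cc(OC)c(OC)c1O | intermediate
7 | 4-hydroxy-5,7,8-trimethoxycoumarin (4-hydroxy-5,7,8-trimethoxy-2H-chromen-2-one) | COc1cc(OC)c2c(O)cc(=O)oc2c1OC | intermediate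
8 | trifluoromethanesulfonic anhydride | O=S(=O)(OS(=O)(=O)C(F)(F)F)C(F)(F)F | starting material
9 | 5,7,8-trimethoxy-2-oxo-2H-chromen-4-yl trifluoromethanesulfonate | COc1cc(OC)c2c(OS(=O)(=O)C(F)(F)F)cc(=O)oc2c1OC | intermediate
10 | 3-hydroxy-4-methoxyphenylboronic acid | COc1ccc(B(O)O)cc1O | starting material
11 | 3'-hydroxy-5,7,8,4'-tetramethoxy-4-phenylcoumarin [4-(3-hydroxy-4-methoxyphenyl)-5,7,8-trimethoxy-2H-chromen-2-one], achiral | COc1ccc(-c2cc(=O)oc3c(OC)c(OC)cc(OC)c23)cc1O | target

**Total step count:** 4
**Longest linear sequence:** 4 steps (1 → 4 → 7 → 9 → 11)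

**Three steps most likely to fail**

Step 1 (one-pot acylation/demethylation). The risk is a mixture of unreacted 3, over-demethylated material and some cleavage of the other ortho-OMe. The fallback sets out from 1 and comes back at 4. Compound 1 is lithiated at the position flanked by two OMe groups (n-BuLi, TMEDA, THF, 0 °C) to give 2,3,4,6-tetramethoxyphenyllithium F1. F1 is quenched with N-methoxy-N-methylacetamide (CC(=O)N(C)OC) to give ketone 3, now isolated without any Lewis acid. A separate chelation-controlled mono-demethylation with BCl3 (1.1 equiv, CH2Cl2, −78 → 0 °C) then gives 4. This replaces the electrophilic acylation by directed ortho-metalation and makes the ether cleavage its own controllable step; it still relies on the same preference for the crowded ortho-OMe.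

Step 3 (triflate formation). The risk is that 9 reverts to 7 by S–O cleavage during work-up, on silica or later under the aqueous base of step 4. The fallback sets out from 7 and comes back at 11. Compound 7 is converted with Bu4NBr/P2O5 (toluene, 100 °C) into 4-bromo-5,7,8-trimethoxycoumarin F2, a C–Br electrophile that cannot fall back to 7. F2 is coupled with 10 (Pd(PPh3)4, aq Na2CO3, dioxane, 90 °C) to give 11 directly.

Step 4 (Suzuki coupling at C4, peri to the 5-OMe). The risks are slow coupling at the hindered position, triflate hydrolysis, and protodeboronation or O-attack by the phenoxide of 10. The fallback sets out from 1 and comes back at 11; it builds the pyranone ring around an aryl ketone instead of coupling onto it.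
- Commercial isovanillic acid (COc1ccc(C(=O)O)cc1O) is acetylated (Ac2O, pyridine) to 3-acetoxy-4-methoxybenzoic acid F3.
- F3 is converted with SOCl2 (cat. DMF, toluene, 70 °C) into 3-acetoxy-4-methoxybenzoyl chloride F4.
- Friedel–Crafts aroylation of 1 with F4 (AlCl3, Et2O/CH2Cl2, 0 °C → rt) proceeds through 5-(2,3,4,6-tetramethoxybenzoyl)-2-methoxyphenyl acetate F5 (not isolated), which is ortho-demethylated in the flask to 5-(2-hydroxy-3,4,6-trimethoxybenzoyl)-2-methoxyphenyl acetate F6.
- Wittig olefination/lactonisation of F6 with ethyl (triphenylphosphoranylidene)acetate (CCOC(=O)C=P(c1ccccc1)(c1ccccc1)c1ccccc1) in refluxing toluene or N,N-diethylaniline gives 2-methoxy-5-(5,7,8-trimethoxy-2-oxo-2H-chromen-4-yl)phenyl acetate F7.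
- Methanolysis of F7 (K2CO3, MeOH, rt, then mild acid) gives 11.

**Further compounds**
F1 | step 1 | 2,3,4,6-tetramethoxyphenyllithium | [Li]c1c(OC)cc(OC)c(OC)c1OC
F2 | step 3 | 4-bromo-5,7,8-trimethoxycoumarin | COc1cc(OC)c2c(Br)cc(=O)oc2c1OC
F3 | step 4 | 3-acetoxy-4-methoxybenzoic acid | COc1ccc(C(=O)O)cc1OC(C)=O
F4 | step 4 | 3-acetoxy-4-methoxybenzoyl chloride | COc1ccc(C(Cl)=O)cc1OC(C)=O
F5 | step 4 | 5-(2,3,4,6-tetramethoxybenzoyl)-2-methoxyphenyl acetate | COc1ccc(C(=O)c2c(OC)cc(OC)c(OC)c2OC)cc1OC(C)=O
F6 | step 4 | 5-(2-hydroxy-3,4,6-trimethoxybenzoyl)-2-methoxyphenyl acetate | COc1ccc(C(=O)c2c(OC)cc(OC)c(OC)c2O)cc1OC(C)=O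
F7 | step 4 | 2-methoxy-5-(5,7,8-trimethoxy-2-oxo-2H-chromen-4-yl)phenyl acetate | COc1ccc(-c2cc(=O)oc3c(OC)c(OC)cc(OC)c23)cc1OC(C)=O
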